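**Plan**

- Numbering: chroman O1, C2–C4, C4a–C8a; side chain C1'–C13' counted from C2.
- Retrosynthesis: with the O6 pivalate and the C1'–C2' saturation set aside, the dihydropyran ring is cut at C3–C4 and O1–C2. The feature that allows this is the benzylic CH2 (C4) ortho to the ring oxygen next to a fully substituted, oxygen-bearing C2. That is the retron of an ortho-quinone methide (C4=C4a–C8a=O1) plus a 1,1-disubstituted alkene (C3=C2), taken here as the end of a 1,3-diene (C3=C2–C1'=C2') so that it outruns the C11'=C12' alkene.
- The diene is cut at C2–C1' (Suzuki coupling), C2'–C3' (acetylide alkylation) and C5'–C6' (copper-catalysed Grignard coupling); the arene is cut at C4–C4a (ortho-formylation).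
- Forward: aryl fragment (steps 1–3), chain diene (steps 4–8), dihydropyran ring closed with the whole chain attached (step 9), then alkene reduction and ester cleavage (steps 10–11).
- Stereochemistry: C8' from (R)-citronellyl bromide, C4' from (S)-3-bromo-2-methylpropan-1-ol, C2 from the chiral acid in step 9.

Key step: step 9

Assumption: which enantiomer of the acid gives the 2S adduct 16 cannot be predicted; the route is written for the imidodiphosphorimidate (accessible from enantiopure BINOL) of the handedness that gives this configuration, to be assigned in a first run. A simple BINOL phosphoric acid is judged too weak to ionise an unstabilised primary benzylic alcohol, hence this stronger, confined acid.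

**Route**

Step 1
Reactants: 1 methylhydroquinone (2-methylbenzene-1,4-diol)
Product: 2 4-hydroxy-3-methylphenyl pivalate
Conditions: PivCl (1.0 equiv), Et3N (1.1 equiv), THF, −20 → 0 °C
Reagents that add atoms: pivaloyl chloride, CC(C)(C)C(=O)Cl
Why: Base-mediated O-acylation in which the bulky acyl chloride should prefer the hydroxyl flanked by two ring hydrogens over the one next to the methyl group, leaving free the phenol that becomes O1; the minor regioisomer and the diester are removed by chromatography.

Step 2
Reactants: 2 4-hydroxy-3-methylphenyl pivalate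
Product: 3 3-formyl-4-hydroxy-5-methylphenyl pivalate
Conditions: MgCl2 (1.5 equiv), Et3N (3.8 equiv), (CH2O)n, MeCN, reflux; aq. HCl work-up
Reagents that add atoms: paraformaldehyde (source of formaldehyde), C=O
Why: Casnati–Skattebøl ortho-formylation: the magnesium phenoxide delivers formaldehyde to the only open ortho position (the other ortho carbon carries the methyl group, the para carbon the pivalate) and a second formaldehyde oxidises the benzylic alkoxide to the aldehyde.

Step 3
Reactants: 3 3-formyl-4-hydroxy-5-methylphenyl pivalate
Product: 4 4-hydroxy-3-(hydroxymethyl)-5-methylphenyl pivalate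
Conditions: NaBH4, THF/MeOH, 0 °C
Reagents that add atoms: none
Why: Sodium borohydride reduction of an aromatic aldehyde to the benzylic alcohol at 0 °C, conditions under which the hindered aryl pivalate should stay intact.

Step 4
Reactants: 5 (R)-citronellyl bromide, (6R)-8-bromo-2,6-dimethyloct-2-ene; 6 (S)-3-bromo-2-methylpropan-1-ol
Product: 9 (2R,6S)-2,6,10-trimethylundec-9-en-1-ol, via Grignard reagent 7 (not isolated), via magnesium alkoxide 8 (not isolated)
Conditions: (a) 5, Mg, THF, 40 °C; (b) 6, MeMgCl (1.0 equiv), THF, −30 °C; then 7 (1.5 equiv), Li2CuCl4 (3 mol %), −30 °C → rt; aq. NH4Cl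
Reagents that add atoms: none
Why: Kochi-type copper-catalysed sp3–sp3 coupling of a primary alkyl Grignard reagent with a primary bromide, the hydroxyl being masked in the flask as its magnesium alkoxide; no bond to either stereocentre is made or broken, so C8' and C4' of the target come unchanged from 5 and 6.

Step 5
Reactants: 9 (2R,6S)-2,6,10-trimethylundec-9-en-1-ol
Product: 10 (2R,6S)-2,6,10-trimethylundec-9-en-1-yl 4-methylbenzenesulfonate
Conditions: TsCl (1.3 equiv), Et3N (2 equiv), 4-(dimethylamino)pyridine (10 mol %), CH2Cl2, 0 °C → rt
Reagents that add atoms: 4-toluenesulfonyl chloride, Cc1ccc(cc1)S(=O)(=O)Cl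
Why: Tosylation of a primary alcohol (sulfonate ester formation) under nucleophilic catalysis, without effect on the neighbouring stereocentre.

Step 6
Reactants: 10 (2R,6S)-2,6,10-trimethylundec-9-en-1-yl 4-methylbenzenesulfonate
Product: 11 (4R,8S)-4,8,12-trimethyltridec-11-en-1-yne
Conditions: LiC≡CH·H2NCH2CH2NH2 (3 equiv), DMSO, 15 °C → rt
Reagents that add atoms: lithium acetylide–ethylenediamine complex, [Li]C#C.NCCN
Why: SN2 alkylation of acetylide by a primary tosylate in DMSO, a standard two-carbon extension that tolerates the β-methyl branch and leaves that stereocentre untouched.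

Step 7
Reactants: 11 (4R,8S)-4,8,12-trimethyltridec-11-en-1-yne
Product: 12 4,4,5,5-tetramethyl-2-[(1E,4R,8S)-4,8,12-trimethyltrideca-1,11-dien-1-yl]-1,3,2-dioxaborolane
Conditions: pinacolborane (1.5 equiv), Cp2Zr(H)Cl (10 mol %), Et3N (10 mol %), neat, 60 °C
Reagents that add atoms: pinacolborane (4,4,5,5-tetramethyl-1,3,2-dioxaborolane), CC1(C)OBOC1(C)C
Why: Zirconocene hydride-catalysed hydroboration of a terminal alkyne: syn addition with boron at the terminal carbon gives the (E)-alkenylboronate, and pinacolborane does not add to the trisubstituted alkene under these conditions.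

Step 8
Reactants: 12 4,4,5,5-tetramethyl-2-[(1E,4R,8S)-4,8,12-trimethyltrideca-1,11-dien-1-yl]-1,3,2-dioxaborolane; 13 2-bromopropene
Product: 14 (3E,6R,10S)-2,6,10,14-tetramethylpentadeca-1,3,13-triene
Conditions: 13 (3 equiv), Pd(PPh3)4 (5 mol %), 2 M aq. NaOH (3 equiv), THF, 50 °C, sealed vessel
Reagents that add atoms: none
Why: Suzuki–Miyaura coupling of an alkenylboronate with an alkenyl bromide under zerovalent palladium catalysis, which proceeds with retention of alkene geometry and gives the (E)-configured 2-methyl-1,3-diene.

Step 9
Reactants: 4 4-hydroxy-3-(hydroxymethyl)-5-methylphenyl pivalate; 14 (3E,6R,10S)-2,6,10,14-tetramethylpentadeca-1,3,13-triene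
Product: 16 (2S)-2,8-dimethyl-2-[(1E,4R,8S)-4,8,12-trimethyltrideca-1,11-dien-1-yl]chroman-6-yl pivalate, via ortho-quinone methide 15 (not isolated)
Conditions: 4 (1.5 equiv, added in portions), HN[P(=NSO2CF3)(O2C20H10Ar2)]2 (Ar = 3,5-(CF3)2C6H3, O2C20H10Ar2 = 3,3'-diaryl-1,1'-binaphthalene-2,2'-diolate; 5 mol % of the enantiomer that delivers (2S)-16), 5 Å molecular sieves, CHCl3, rt
Reagents that add atoms: none
Why: Proposed new method: the strong, confined acid should ionise the benzylic C–OH bond of 4 (loss of water) and keep the resulting ortho-quinone methide 15 hydrogen-bonded through its carbonyl oxygen to the chiral anion, where the unsubstituted CH2 end of the diene adds to the exocyclic methylene (new C3–C4 bond) while the oxygen closes onto the incipient tertiary allylic cation (new O1–C2 bond) in one asynchronous, inverse-electron-demand [4+2] event. The nearest established reaction types are chiral phosphoric acid-catalysed hetero-Diels–Alder reactions of acid-generated ortho-quinone methides with styrenes, enol ethers and tethered unactivated alkenes, and the uncatalysed thermal cycloaddition of ortho-quinone methides with isoprene that gives racemic 2-methyl-2-vinylchromans; neither has been shown intermolecularly and enantioselectively for an unactivated 1,3-diene and a quinone methide lacking a stabilising aryl group. The dihydropyran ring is closed by the cycloaddition itself, and were the process stepwise the closure would be a 6-exo attack of O1 on C2 (the C1'=C2' bond stays outside the ring) in preference to an eight-membered closure at C2'. The only new stereocentre, C2, is controlled by the catalyst, whose pocket has to tell the methyl from the alkenyl substituent on the flat C2 terminus, the C4' and C8' centres being too remote to matter. The step also needs chemoselectivity for the diene over the isolated C11'=C12' alkene and regioselectivity for the 1,1-disubstituted terminus, which conjugation (an allyl-stabilised cation reached through the least hindered CH2) should provide, and the acyloxy group at C6 keeps the arene poor enough to resist benzylation by a second quinone methide.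

Step 10
Reactants: 16 (2S)-2,8-dimethyl-2-[(1E,4R,8S)-4,8,12-trimethyltrideca-1,11-dien-1-yl]chroman-6-yl pivalate
Product: 17 (2R)-2,8-dimethyl-2-[(4R,8S)-4,8,12-trimethyltridec-11-en-1-yl]chroman-6-yl pivalate
Conditions: KO2CN=NCO2K (dipotassium azodicarboxylate, about 3 equiv in portions), AcOH, CH2Cl2/MeOH, 0 °C → rt, stopped short of full conversion; AgNO3-impregnated silica for purification, recovered 16 recycled
Reagents that add atoms: none
Why: Diimide reduction (concerted syn transfer of two hydrogens) is known to be markedly faster for 1,2-disubstituted than for trisubstituted alkenes, so with the reagent dosed in portions the C1'=C2' bond should be saturated while the C11'=C12' alkene, the ester and the allylic C2–O1 bond (no metal, hence no hydrogenolysis) are kept; C2 is not touched, its descriptor changing from S to R only through the priority rules.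

Step 11
Reactants: 17 (2R)-2,8-dimethyl-2-[(4R,8S)-4,8,12-trimethyltridec-11-en-1-yl]chroman-6-yl pivalate
Product: 18 (2R)-2,8-dimethyl-2-[(4R,8S)-4,8,12-trimethyltridec-11-en-1-yl]chroman-6-ol (CNP0221369.1)
Conditions: LiAlH4 (2 equiv), THF, 0 °C; aqueous work-up under argon
Reagents that add atoms: none
Why: Reductive cleavage of the aryl ester with LiAlH4 (hydride acyl substitution) frees the phenol, isolated alkenes being inert to the reagent.

**Compound list**

1 | methylhydroquinone (2-methylbenzene-1,4-diol) | Cc1cc(O)ccc1O | starting material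
2 | 4-hydroxy-3-methylphenyl pivalate | Cc1cc(OC(=O)C(C)(C)C)ccc1O | intermediate
3 | 3-formyl-4-hydroxy-5-methylphenyl pivalate | Cc1cc(OC(=O)C(C)(C)C)cc(C=O)c1O | intermediate
4 | 4-hydroxy-3-(hydroxymethyl)-5-methylphenyl pivalate | Cc1cc(OC(=O)C(C)(C)C)cc(CO)c1O | intermediate
5 | (R)-citronellyl bromide, (6R)-8-bromo-2,6-dimethyloct-2-ene | CC(C)=CCC[C@@H](C)CCBr | starting material
6 | (S)-3-bromo-2-methylpropan-1-ol | BrC[C@@H](C)CO | starting material
7 | [(3R)-3,7-dimethyloct-6-en-1-yl]magnesium bromide | CC(C)=CCC[C@@H](C)CC[Mg]Br | intermediate (not isolated)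
8 | chloromagnesium (2S)-3-bromo-2-methylpropan-1-olate | BrC[C@@H](C)CO[Mg]Cl | intermediate (not isolated)
9 | (2R,6S)-2,6,10-trimethylundec-9-en-1-ol | CC(C)=CCC[C@@H](C)CCC[C@@H](C)CO | intermediate
10 | (2R,6S)-2,6,10-trimethylundec-9-en-1-yl 4-methylbenzenesulfonate | CC(C)=CCC[C@@H](C)CCC[C@@H](C)COS(=O)(=O)c1ccc(C)cc1 | intermediate
11 | (4R,8S)-4,8,12-trimethyltridec-11-en-1-yne | CC(C)=CCC[C@@H](C)CCC[C@@H](C)CC#C | intermediate
12 | 4,4,5,5-tetramethyl-2-[(1E,4R,8S)-4,8,12-trimethyltrideca-1,11-dien-1-yl]-1,3,2-dioxaborolane | CC(C)=CCC[C@@H](C)CCC[C@@H](C)C/C=C/B1OC(C)(C)C(C)(C)O1 | intermediate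
13 | 2-bromopropene | C=C(C)Br | starting material
14 | (3E,6R,10S)-2,6,10,14-tetramethylpentadeca-1,3,13-triene | CC(C)=CCC[C@@H](C)CCC[C@@H](C)C/C=C/C(C)=C | intermediate
15 | 5-methyl-3-methylidene-4-oxocyclohexa-1,5-dien-1-yl pivalate (ortho-quinone methide) | CC1=CC(OC(=O)C(C)(C)C)=CC(=C)C1=O | intermediate (not isolated)
16 | (2S)-2,8-dimethyl-2-[(1E,4R,8S)-4,8,12-trimethyltrideca-1,11-dien-1-yl]chroman-6-yl pivalate | CC(C)=CCC[C@@H](C)CCC[C@@H](C)C/C=C/[C@]1(C)CCc2cc(OC(=O)C(C)(C)C)cc(C)c2O1 | intermediate
17 | (2R)-2,8-dimethyl-2-[(4R,8S)-4,8,12-trimethyltridec-11-en-1-yl]chroman-6-yl pivalate | CC(C)=CCC[C@@H](C)CCC[C@@H](C)CCC[C@]1(C)CCc2cc(OC(=O)C(C)(C)C)cc(C)c2O1 | intermediate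
18 | (2R)-2,8-dimethyl-2-[(4R,8S)-4,8,12-trimethyltridec-11-en-1-yl]chroman-6-ol | CC(C)=CCC[C@@H](C)CCC[C@@H](C)CCC[C@]1(C)CCc2cc(O)cc(C)c2O1 | target

**Count**

Total steps: 11. Longest linear sequence: 8 steps (steps 4–11, from 5 and 6 to 18).

**Steps most likely to fail**

Step 9 (proposed new method). The acid may ionise the primary benzylic alcohol too slowly, the quinone methide may be lost to self-condensation or arene benzylation before it meets the diene, the acid may protonate the diene, or the pocket may discriminate the two faces of C2 poorly. The fallback sets out from 4 and 14 and gives up catalyst control. The two are heated without any acid (toluene, sealed tube, about 170 °C), the known thermal mode of quinone methide–diene cycloaddition. This should give 16 together with its C2 epimer (2R)-2,8-dimethyl-2-[(1E,4R,8S)-4,8,12-trimethyltrideca-1,11-dien-1-yl]chroman-6-yl pivalate F1. The two epimers are then separated by preparative HPLC on a cellulose tris(3,5-dimethylphenylcarbamate) phase, so that the C2 configuration comes from separation instead of from the bond-forming step, and the route is rejoined at 16.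

Step 10. Over-reduction may occur: the rate difference between the hindered C1'=C2' alkene and the trisubstituted C11'=C12' alkene may be too small, so that the chain-end alkene is lost before the first is consumed. The fallback sets out from 16 and masks the electron-rich alkene first. Epoxidation (mCPBA, NaHCO3, CH2Cl2, 0 °C) should give (2S)-2-[(1E,4R,8S)-10-(3,3-dimethyloxiran-2-yl)-4,8-dimethyldec-1-en-1-yl]-2,8-dimethylchroman-6-yl pivalate F2 as both epoxide epimers. Hydrogenation (H2, Pt/C, EtOAc) then gives (2R)-2-[(4R,8S)-10-(3,3-dimethyloxiran-2-yl)-4,8-dimethyldecyl]-2,8-dimethylchroman-6-yl pivalate F3. Reductive deoxygenation (Zn, NaI, NaOAc, AcOH, rt) returns the alkene, which has no geometry to lose, and the route is rejoined at 17.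

Step 4. The coupling may stall because the magnesium alkoxide precipitates or closes to an oxetane, leaving the Grignard reagent to homocouple or be reduced. The fallback sets out from 6 and uses a covalent protecting group. Silylation (TBSCl, imidazole, CH2Cl2) gives [(2S)-3-bromo-2-methylpropoxy](tert-butyl)dimethylsilane F4. This is coupled with Grignard reagent 7 under the same Li2CuCl4 catalysis to give tert-butyldimethyl{[(2R,6S)-2,6,10-trimethylundec-9-en-1-yl]oxy}silane F5. Bu4NF in THF then frees the alcohol and the route is rejoined at 9.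

**Further compounds**

F1 | step 9 | (2R)-2,8-dimethyl-2-[(1E,4R,8S)-4,8,12-trimethyltrideca-1,11-dien-1-yl]chroman-6-yl pivalate | CC(C)=CCC[C@@H](C)CCC[C@@H](C)C/C=C/[C@@]1(C)CCc2cc(OC(=O)C(C)(C)C)cc(C)c2O1
F2 | step 10 | (2S)-2-[(1E,4R,8S)-10-(3,3-dimethyloxiran-2-yl)-4,8-dimethyldec-1-en-1-yl]-2,8-dimethylchroman-6-yl pivalate (both epoxide epimers) | CC1(C)OC1CC[C@@H](C)CCC[C@@H](C)C/C=C/[C@]2(C)CCc3cc(OC(=O)C(C)(C)C)cc(C)c3O2
F3 | step 10 | (2R)-2-[(4R,8S)-10-(3,3-dimethyloxiran-2-yl)-4,8-dimethyldecyl]-2,8-dimethylchroman-6-yl pivalate (both epoxide epimers) | CC1(C)OC1CC[C@@H](C)CCC[C@@H](C)CCC[C@]2(C)CCc3cc(OC(=O)C(C)(C)C)cc(C)c3O2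
F4 | step 4 | [(2S)-3-bromo-2-methylpropoxy](tert-butyl)dimethylsilane | BrC[C@@H](C)CO[Si](C)(C)C(C)(C)C
F5 | step 4 | tert-butyldimethyl{[(2R,6S)-2,6,10-trimethylundec-9-en-1-yl]oxy}silane | CC(C)=CCC[C@@H](C)CCC[C@@H](C)CO[Si](C)(C)C(C)(C)C
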